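## Structural features

18 is an achiral dihydrochalcone: a 3,4-dihydroxyphenyl ring is joined through a CH2–CH2–C(=O) chain to C7 of a 3-methyl-2,5-dihydro-1-benzoxepine. Ring A (C5a, C6, C7, C8, C9, C9a) is a phloroglucinol nucleus with one free position, C9. The hydroxyls on C6 and C8 flank the acyl carbon C7 and are both hydrogen-bonded to the ketone; the third oxygen, O1 on C9a, lies para to C7 and belongs to the seven-membered ring O1–C2H2–C3(CH3)=C4H–C5H2, fused to ring A across C5a–C9a. There is no stereocentre, so none stand next to each other; the only geometric element is the ring alkene C3=C4, which must be cis in the ring and must carry its methyl group on C3, next to the oxygen-bound C2. The fragile parts are the catechol (oxidation), the electron-rich ring A, the C5 methylene (benzylic and allylic at once), the allyl aryl ether O1–C2, and the trisubstituted alkene, which acid could shift or trap with the C6 hydroxyl. The real difficulty is regiochemical: O1, C5 and the acyl group must be placed on a ring whose three oxygens, and whose C7 and C9 positions, are hard to tell apart, and a seven-membered ring must be closed with the alkene in a defined place. The key step exploits the chain O1–C2–C3(CH3)=C4–C5 together with the C5a=C9a bond: if ring A is temporarily non-aromatic with a ketone at C6, then C9a=C5a–…/O1–C2–C3=C4 is an allyl vinyl ether, the [3,3] isomer of a 2-isopropenylcyclopropane that is spiro-linked at C5a and has its carbonyl carbon at C9a.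

## Logic of the disconnections

**18 ⇒ 17.** The two aryl O–CH2 acetal bonds on the distal ring are cut last. A free catechol would not survive the enolate and the oxidants used earlier, and 17 already contains every skeletal bond of 18. The forward step must cleave two acetals without protonating C3=C4, ionising O1–C2, or letting the C6 hydroxyl add to the alkene.

**17 ⇒ 15 (through 16).** No skeletal bond is cut. Ring A of 17 is read as the enol form of the triketone 16, and the C8 carbonyl of 16 is taken back to the carbinol of 15. This gives up aromaticity deliberately, so that C5a=C9a becomes an enol-ether double bond, the form the key step delivers. The forward oxidation must stop at the ketone; tautomerisation then makes the arene.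

**15 ⇒ 14.** The O–Si bond at C8 is restored. The C8 oxygen must stay masked until the acyl group is at the ketone level, otherwise ring A would aromatise to an electron-rich hydroxybenzyl alcohol. The forward desilylation must not expel the C8 oxygen.

**14 ⇒ 13 ⇒ 8 + 11.** After lowering the side-chain carbonyl to a carbinol, the C7–C(carbinol) bond is cut as an aldol. C7 is the only α-carbon of the C6 ketone that can be deprotonated kinetically, so the acyl position follows from the position of the ketone and not from a contest between C7 and C9 of an arene. The cut divides the molecule into two halves of similar size. The forward step needs a kinetic enolate that neither expels the β-silyloxy group nor equilibrates.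

**8 ⇒ 7.** This is the strategic cut. O1–C2 is broken and C4–C5a is formed in the retro direction, which turns the dihydrooxepine into a spiro 2-isopropenylcyclopropane with two equivalent carbonyls. Mapping: C2 from the isopropenyl CH2, C3 from its central carbon, C4 and C5 from the cyclopropane CH and CH2, C5a from the spiro carbon, C9a and O1 from one carbonyl, C6 from the other. Re-derived atom by atom from 18, the structures of 7 and 8 need no correction. The forward step must be concerted; a stepwise opening would give a five-membered enol ether.

**7 ⇒ 4 + 5 (through 6).** Both cyclopropane bonds to the spiro carbon are cut, which leads to a symmetric 1,3-dione and a C5 bis-electrophile. The forward reaction must start at the CH2Br remote from the methyl group, so that the SN2′ closure places the isopropenyl group on the ring CH, and it must close on carbon.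

**4 ⇒ 2 ⇒ 1.** The O–Si bond is removed, then one hydride and one proton are taken from the carbinol carbon. The whole C6 ring with its three oxygens is thus bought as 1, one oxygen being stored at the alcohol level until step 10. The forward reduction must stop after one carbonyl.

**11 ⇒ 10 ⇒ 9.** The aldehyde is taken back to an ester, and the three O–CH2 bonds of the protecting groups are cut. The forward steps are a single protection of all three acidic OH groups and a partial reduction.

## Other disconnections considered

**Alternative 1:** The cut runs through ring A itself, between the acyl-bearing C7 and a neighbouring hydroxylated ring carbon. In the forward direction Mg(OMe)2 opens the pyrone A2 to a magnesium-chelated methyl 3,5,7-trioxo ester; the carbanion between the two ketones at the side-chain end attacks the ester carbonyl (Claisen mode) and A1 results after loss of methoxide and enolisation.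

- In its favour: the acyl group is placed between two hydroxyls with certainty, ring A arrives aromatic with no redox step, and no elimination-prone β-oxygenated ketone appears. On these three points it is better than the chosen plan. A2 is one C–C bond away from commercial building blocks, so A1 should need about four steps, which is also better up to that stage.
- Against it here: A1 contains nothing of the oxepine. O1–C2, the C3=C4 alkene and C5–C5a must still be made on a ring with three phenolic hydroxyls. This means selective alkylation of the para oxygen, C-allylation next to it (for example by aromatic Claisen rearrangement), a second O-alkylation and a ring closure, with the ortho hydroxyls protected or tolerated: five or six further operations, each with a chemoselectivity question. The chelate must also steer the cyclisation to the Claisen mode and away from the aldol mode.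
- Comparison. Structure: the chosen plan fixes the oxepine first and derives the ring-A pattern from it, while Alternative 1 fixes ring A first; the symmetry of A1 makes its two free ring carbons equivalent, so on C-site choice the two are equal. Mechanism: an ionic condensation under chelate control against a concerted pericyclic shift, both well understood. Step economy: roughly equal overall (ten to eleven steps), with Alternative 1 faster to the acylphloroglucinol and slower afterwards.

**Alternative 2:** The cut is the aryl ether bond O1–C9a. In the forward direction KOtBu deprotonates the (Z)-allylic alcohol of A4; the alkoxide adds to C9a, the Meisenheimer intermediate is stabilised by the para formyl group, and loss of fluoride closes the seven-membered ring to A3.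

- In its favour: ring A is aromatic throughout, so no redox adjustment is needed, which is better than the chosen plan. The formyl group both activates the substitution and is the handle for the side chain, the two acetal-protected oxygens are meta to fluorine and do not deactivate it, and the functional group at C7 is fixed by the substitution pattern, which equals the chosen plan in regiochemical certainty.
- Against it here: A4 is a pentasubstituted benzene carrying a stereodefined (Z)-trisubstituted allylic alcohol; only the Z isomer can cyclise, and its preparation is estimated at seven or eight steps. The strong base may move the alkene into conjugation through the doubly activated C5 methylene. After A3 three more operations remain (addition of a 2-arylethyl nucleophile, oxidation, acidic deprotection with the same alkene question as step 11).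
- Comparison. Structure: the chosen plan obtains the cis alkene automatically and never needs an acyclic alkene of defined geometry. Mechanism: the alternative's addition–elimination is irreversible and robust, a point in its favour, whereas the chosen rearrangement is an equilibrium. Step economy: the alternative is estimated to be two or three steps longer.

**Alternative 3:** The cut is C4–C5. In the forward direction Sc(OTf)3 ionises the benzylic alcohol of A6 to a cation stabilised by the three ring oxygens; the tethered (Z)-vinylsilane attacks through its silicon-bearing carbon, and the β-silyl cation at C3 loses silicon, leaving C3=C4 in A5.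

- In its favour: the reaction is catalytic and mild, the alkene position is dictated by the β-silicon effect (equal to the chosen plan in certainty), ring A is aromatic throughout, and the bicyclic core should be reached in fewer steps than in the chosen plan.
- Against it here: A5 has no acyl group, so C7 must later be acylated in competition with C9, both flanked by two oxygens. Silyl ethers direct lithiation poorly, and Friedel–Crafts conditions are not tolerated by the allyl aryl ether. This is exactly the C7/C9 problem the chosen plan avoids. In addition, the cation can alkylate another electron-rich ring intermolecularly, seven-membered closure through a cation is not fast, and the (Z)-vinylsilane must be made stereoselectively.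
- Comparison. Structure: the alternative solves the oxepine but not the acyl position; the chosen plan solves both from one ketone. Mechanism: stepwise cationic against concerted and neutral. Step economy: shorter to the core, longer and less certain in the endgame, so at best equal overall.

Key step: step 4

Assumption (remark on the chemistry): 18 has no stereocentre; the stereocentres of the intermediates are transient, so racemates and diastereomer mixtures are carried forward and one stereoisomer is drawn for each. Locants O1–C9a used for intermediates are those of the benzoxepine of 18.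

## Route

**Step 1**
Reactants: 1 phloroglucinol
Product: 2 5-hydroxycyclohexane-1,3-dione
Conditions: NaBH4, H2O, rt; then aq. HCl to pH 3, 0 °C
Reagents that add atoms: none
Why: Borohydride carbonyl reduction: in water phloroglucinol reacts through its keto tautomer, one C=O takes up hydride, and the product, a vinylogous acid that is ionised in the basic medium, resists further hydride; cold, mild acidification avoids dehydration to resorcinol.

**Step 2**
Reactants: 2 5-hydroxycyclohexane-1,3-dione
Product: 4 5-(tert-butyldimethylsilyloxy)cyclohexane-1,3-dione, via bis-silyl enol ether 3 (not isolated)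
Conditions: TBSCl, imidazole, DMF, 0 °C to rt; then aq. citric acid, THF, 0 °C
Reagents that add atoms: tert-butyldimethylsilyl chloride, CC(C)(C)[Si](C)(C)Cl
Why: Silylation caps the secondary alcohol and also the acidic enol oxygen to give 3; the vinylogous silyl ester is far more labile than the alkyl silyl ether, so brief mild aqueous acid should return the free dione with the C5 ether intact.

**Step 3**
Reactants: 4 5-(tert-butyldimethylsilyloxy)cyclohexane-1,3-dione; 5 (E)-1,4-dibromo-2-methylbut-2-ene
Product: 7 6-(tert-butyldimethylsilyloxy)-1-(prop-1-en-2-yl)spiro[2.5]octane-4,8-dione, via monoalkylated allylic bromide 6 (not isolated)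
Conditions: K2CO3, MeCN, rt; aqueous work-up below 25 °C
Reagents that add atoms: none
Why: Double alkylation of a cyclic 1,3-dione with a 1,4-dihalobut-2-ene (known spirocyclopropanation): the C2 enolate attacks the less hindered, prenyl-type CH2Br remote from the methyl group to give 6, whose enolate closes by 3-exo SN2′ displacement of the second bromide. The cyclopropane CH is formed without control relative to the silyloxy carbon, and both diastereomers are used; MeCN keeps KBr out of solution, which limits bromide-induced reopening of the product.

**Step 4**
Reactants: 7 6-(tert-butyldimethylsilyloxy)-1-(prop-1-en-2-yl)spiro[2.5]octane-4,8-dione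
Product: 8 8-(tert-butyldimethylsilyloxy)-3-methyl-2,5,8,9-tetrahydro-1-benzoxepin-6(7H)-one
Conditions: PhMe (degassed, dilute), 90 °C, NaHCO3-washed glassware
Reagents that add atoms: none
Why: Heating brings the carbonyl that is cis to the isopropenyl group and the C=CH2 terminus together in a six-centre boat transition state: the carbonyl oxygen bonds to the isopropenyl CH2 (O1–C2) while the cyclopropane bond between the isopropenyl-bearing carbon and the spiro carbon (C4–C5a) breaks and the π bonds move to C3=C4 and C5a=C9a. This is the retro-Claisen (oxa-Cope) rearrangement of 1,1-diacyl-2-vinylcyclopropanes, the oxygen analogue of the cis-divinylcyclopropane Cope rearrangement, and it is known for spirocyclopropanes of cyclohexane-1,3-diones. The seven-membered ring is not closed end to end but arises by sigmatropic expansion of the three-membered ring, which is why the new alkene can only be cis and the methyl group can only end up on C3. No stereocentre is created: the cyclopropane CH becomes sp2, the spiro carbon loses its stereogenicity and C8 is untouched, so both diastereomers of 7 should give the same racemic 8. The step needs periselectivity for the concerted path over ionic or diradical opening of the donor–acceptor cyclopropane, which would end in the 2-isopropenyl-2,3-dihydrofuran isomer; the geminal dicarbonyl group secures a cis carbonyl in every molecule, and a neutral medium free of halide, Lewis acids and amines removes the triggers of the stepwise path. The two carbonyls are constitutionally equivalent, so there is no regiochemical choice. Release of cyclopropane strain, the conjugation of the new vinylogous ester and the more substituted alkene should place the equilibrium on the side of 8.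

**Step 5**
Reactants: 9 3-(3,4-dihydroxyphenyl)propanoic acid
Product: 10 methoxymethyl 3-[3,4-bis(methoxymethoxy)phenyl]propanoate
Conditions: MOMCl, i-Pr2NEt, CH2Cl2, 0 °C to rt
Reagents that add atoms: chloromethyl methyl ether, COCCl
Why: O-Alkylation of both phenols and of the carboxylate with a hindered amine base; the methoxymethyl ester serves as the ester for step 6, so no separate esterification is needed.

**Step 6**
Reactants: 10 methoxymethyl 3-[3,4-bis(methoxymethoxy)phenyl]propanoate
Product: 11 3-[3,4-bis(methoxymethoxy)phenyl]propanal
Conditions: i-Bu2AlH, CH2Cl2, −78 °C; then MeOH, aq. potassium sodium tartrate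
Reagents that add atoms: none
Why: Partial reduction of an ester by i-Bu2AlH: the tetrahedral aluminium adduct persists at −78 °C and releases the aldehyde only on hydrolytic work-up; aryl methoxymethyl ethers are inert under these conditions.

**Step 7**
Reactants: 8 8-(tert-butyldimethylsilyloxy)-3-methyl-2,5,8,9-tetrahydro-1-benzoxepin-6(7H)-one; 11 3-[3,4-bis(methoxymethoxy)phenyl]propanal
Product: 13 7-{3-[3,4-bis(methoxymethoxy)phenyl]-1-hydroxypropyl}-8-(tert-butyldimethylsilyloxy)-3-methyl-2,5,8,9-tetrahydro-1-benzoxepin-6(7H)-one, via lithium enolate 12 (not isolated)
Conditions: LiN(i-Pr)2 (LDA), THF, −78 °C; then 11, −78 °C; AcOH, −78 °C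
Reagents that add atoms: none
Why: Directed aldol addition: the amide base removes the kinetically accessible α′-proton of the vinylogous ester at C7 (as in Stork–Danheiser chemistry) and enolate 12 adds to the aldehyde, so the side chain is attached at C7 by construction. The new stereocentres at C7 and the carbinol carbon (attack expected mainly trans to the C8 silyloxy group) need no control because steps 8 and 10 erase them; the cold acidic quench forestalls retro-aldol cleavage and β-elimination of the silyloxy group.

**Step 8**
Reactants: 13 7-{3-[3,4-bis(methoxymethoxy)phenyl]-1-hydroxypropyl}-8-(tert-butyldimethylsilyloxy)-3-methyl-2,5,8,9-tetrahydro-1-benzoxepin-6(7H)-one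
Product: 14 7-{3-[3,4-bis(methoxymethoxy)phenyl]propanoyl}-8-(tert-butyldimethylsilyloxy)-3-methyl-2,5,8,9-tetrahydro-1-benzoxepin-6(7H)-one
Conditions: Dess–Martin periodinane (1.2 equiv), NaHCO3, CH2Cl2, 0 °C to rt
Reagents that add atoms: none
Why: Dess–Martin oxidation of a β-hydroxy ketone to the β-diketone, a transformation for which this reagent is well suited; C8 stays protected so ring A cannot yet aromatise, and only a small excess is used because the enolised product could be oxidised further at C7.

**Step 9**
Reactants: 14 7-{3-[3,4-bis(methoxymethoxy)phenyl]propanoyl}-8-(tert-butyldimethylsilyloxy)-3-methyl-2,5,8,9-tetrahydro-1-benzoxepin-6(7H)-one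
Product: 15 7-{3-[3,4-bis(methoxymethoxy)phenyl]propanoyl}-8-hydroxy-3-methyl-2,5,8,9-tetrahydro-1-benzoxepin-6(7H)-one
Conditions: HF·pyridine, pyridine, THF, 0 °C to rt
Reagents that add atoms: none
Why: Fluoride cleavage of the secondary silyl ether under pyridine-buffered conditions that leave aryl methoxymethyl ethers, the enol ether and the β-diketone untouched; the buffered, cold medium is chosen because 15 could lose water from C8 with aromatisation under stronger acid or base.

**Step 10**
Reactants: 15 7-{3-[3,4-bis(methoxymethoxy)phenyl]propanoyl}-8-hydroxy-3-methyl-2,5,8,9-tetrahydro-1-benzoxepin-6(7H)-one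
Product: 17 1-(6,8-dihydroxy-3-methyl-2,5-dihydro-1-benzoxepin-7-yl)-3-[3,4-bis(methoxymethoxy)phenyl]propan-1-one, via triketone tautomer 16 (not isolated)
Conditions: Dess–Martin periodinane (1.3 equiv), NaHCO3, CH2Cl2, 0 °C
Reagents that add atoms: none
Why: Dess–Martin oxidation of the C8 carbinol gives triketone 16, the keto tautomer of a phloroglucinol, which should enolise at once to aromatic 17 and thereby remove the last stereocentre. The product is an acylphloroglucinol whose hydroxyls are hydrogen-bonded to the ketone and whose ring is deactivated by the acyl group, which should protect it from the pentavalent iodine reagent.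

**Step 11**
Reactants: 17 1-(6,8-dihydroxy-3-methyl-2,5-dihydro-1-benzoxepin-7-yl)-3-[3,4-bis(methoxymethoxy)phenyl]propan-1-one
Product: 18 1-(6,8-dihydroxy-3-methyl-2,5-dihydro-1-benzoxepin-7-yl)-3-(3,4-dihydroxyphenyl)propan-1-one
Conditions: HCl (ca. 1 M in MeOH), rt, argon
Reagents that add atoms: none
Why: Acid-catalysed transacetalisation of the two aryl methoxymethyl ethers to methanol, giving dimethoxymethane; dilute methanolic HCl at room temperature should be too weak to protonate the trisubstituted alkene or ionise the allyl aryl ether, and exclusion of air protects the liberated catechol.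

## Compound list

1 | phloroglucinol (benzene-1,3,5-triol) | Oc1cc(O)cc(O)c1 | starting material
2 | 5-hydroxycyclohexane-1,3-dione (achiral; largely enolised) | O=C1CC(O)CC(=O)C1 | intermediate
3 | 3,5-bis(tert-butyldimethylsilyloxy)cyclohex-2-en-1-one (racemic, one enantiomer drawn; not isolated) | O=C1C=C(O[Si](C)(C)C(C)(C)C)C[C@H](O[Si](C)(C)C(C)(C)C)C1 | intermediate
4 | 5-(tert-butyldimethylsilyloxy)cyclohexane-1,3-dione (achiral) | O=C1CC(O[Si](C)(C)C(C)(C)C)CC(=O)C1 | intermediate
5 | (E)-1,4-dibromo-2-methylbut-2-ene | BrC/C=C(\C)CBr | starting material
6 | 2-[(2E)-4-bromo-3-methylbut-2-en-1-yl]-5-(tert-butyldimethylsilyloxy)cyclohexane-1,3-dione (enolised at C2, no fixed configuration; not isolated) | O=C1CC(O[Si](C)(C)C(C)(C)C)CC(=O)C1C/C=C(\C)CBr | intermediate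
7 | 6-(tert-butyldimethylsilyloxy)-1-(prop-1-en-2-yl)spiro[2.5]octane-4,8-dione (racemic; both diastereomers, one drawn) | C=C(C)[C@H]1C[C@@]12C(=O)C[C@H](O[Si](C)(C)C(C)(C)C)CC2=O | intermediate
8 | 8-(tert-butyldimethylsilyloxy)-3-methyl-2,5,8,9-tetrahydro-1-benzoxepin-6(7H)-one (racemic, one enantiomer drawn) | CC1=CCC2=C(OC1)C[C@H](O[Si](C)(C)C(C)(C)C)CC2=O | intermediate
9 | 3-(3,4-dihydroxyphenyl)propanoic acid | OC(=O)CCc1ccc(O)c(O)c1 | starting material
10 | methoxymethyl 3-[3,4-bis(methoxymethoxy)phenyl]propanoate | COCOC(=O)CCc1ccc(OCOC)c(OCOC)c1 | intermediate
11 | 3-[3,4-bis(methoxymethoxy)phenyl]propanal | O=CCCc1ccc(OCOC)c(OCOC)c1 | intermediate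
12 | lithium 8-(tert-butyldimethylsilyloxy)-3-methyl-2,5,8,9-tetrahydro-1-benzoxepin-6-olate (C6=C7 enolate of 8; racemic; not isolated) | [Li+].CC1=CCC2=C(OC1)C[C@H](O[Si](C)(C)C(C)(C)C)C=C2[O-] | intermediate
13 | 7-{3-[3,4-bis(methoxymethoxy)phenyl]-1-hydroxypropyl}-8-(tert-butyldimethylsilyloxy)-3-methyl-2,5,8,9-tetrahydro-1-benzoxepin-6(7H)-one (racemic; diastereomer mixture at C7 and the carbinol carbon, left undefined) | CC1=CCC2=C(OC1)C[C@H](O[Si](C)(C)C(C)(C)C)C(C(O)CCc3ccc(OCOC)c(OCOC)c3)C2=O | intermediate
14 | 7-{3-[3,4-bis(methoxymethoxy)phenyl]propanoyl}-8-(tert-butyldimethylsilyloxy)-3-methyl-2,5,8,9-tetrahydro-1-benzoxepin-6(7H)-one (racemic; C7 enolised, drawn as the keto form) | CC1=CCC2=C(OC1)C[C@H](O[Si](C)(C)C(C)(C)C)C(C(=O)CCc3ccc(OCOC)c(OCOC)c3)C2=O | intermediate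
15 | 7-{3-[3,4-bis(methoxymethoxy)phenyl]propanoyl}-8-hydroxy-3-methyl-2,5,8,9-tetrahydro-1-benzoxepin-6(7H)-one (racemic; C7 enolised) | CC1=CCC2=C(OC1)C[C@H](O)C(C(=O)CCc3ccc(OCOC)c(OCOC)c3)C2=O | intermediate
16 | 7-{3-[3,4-bis(methoxymethoxy)phenyl]propanoyl}-3-methyl-2,5-dihydro-1-benzoxepine-6,8(7H,9H)-dione (keto tautomer of 17; not isolated) | CC1=CCC2=C(OC1)CC(=O)C(C(=O)CCc3ccc(OCOC)c(OCOC)c3)C2=O | intermediate
17 | 1-(6,8-dihydroxy-3-methyl-2,5-dihydro-1-benzoxepin-7-yl)-3-[3,4-bis(methoxymethoxy)phenyl]propan-1-one (achiral) | CC1=CCc2c(cc(O)c(C(=O)CCc3ccc(OCOC)c(OCOC)c3)c2O)OC1 | intermediate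
18 | 1-(6,8-dihydroxy-3-methyl-2,5-dihydro-1-benzoxepin-7-yl)-3-(3,4-dihydroxyphenyl)propan-1-one (achiral) | CC1=CCc2c(cc(O)c(C(=O)CCc3ccc(O)c(O)c3)c2O)OC1 | target

## Step count and least certain steps

Total step count: 11. Longest linear sequence: 9 (steps 1, 2, 3, 4, 7, 8, 9, 10, 11); steps 5 and 6 form the side branch to 11.

**Step 4 (key step).** The most likely failure is that a stepwise opening of the donor–acceptor cyclopropane, triggered by traces of acid, halide or radicals, outruns the concerted shift and closes to the five-membered enol ether. Conversion may also stall if the equilibrium is less one-sided than expected. The fallback sets out from 4 and returns at 8 by ring-closing metathesis. Zerovalent-palladium-catalysed C-allylation of 4 (Pd(PPh3)4, allyl acetate, THF; Tsuji–Trost) would give 2-allyl-5-(tert-butyldimethylsilyloxy)cyclohexane-1,3-dione F1. Mitsunobu O-alkylation with 2-methylprop-2-en-1-ol (PPh3, diisopropyl azodicarboxylate, THF) would give the vinylogous ester 2-allyl-5-(tert-butyldimethylsilyloxy)-3-[(2-methylprop-2-en-1-yl)oxy]cyclohex-2-en-1-one F2. The second-generation Grubbs catalyst (H2IMes)(PCy3)Cl2Ru=CHPh in toluene at 80 °C would then close C3=C4 and deliver 8.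

**Step 3.** The first alkylation may occur on oxygen or at the CH2Br next to the methyl group, which would lead after rearrangement to the 4-methyl isomer. The product may also be reopened by bromide and reclosed on oxygen. The fallback sets out from 4 and returns at 7, making the two C–C bonds in separate operations with a unit whose leaving groups differ: (E)-4-bromo-1-chloro-2-methylbut-2-ene F3, obtainable from 1-chloro-2-methylbut-3-en-2-ol and PBr3 with allylic transposition. K2CO3 in acetone would alkylate 4 at the bromide terminus only and give 2-[(2E)-4-chloro-3-methylbut-2-en-1-yl]-5-(tert-butyldimethylsilyloxy)cyclohexane-1,3-dione F4. After purification, F4 would be closed to 7 with Cs2CO3 in MeCN by SN2′ loss of chloride.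

**Step 7.** The lithium enolate may expel silanolate from C8 (loss of the C8 oxygen and premature aromatisation), exchange protons with the enolisable aldehyde, or undergo retro-aldol cleavage on warming. The fallback sets out from 8 and returns at 14, which also makes step 8 unnecessary. Saponification of 10 (LiOH, THF/H2O) would give 3-[3,4-bis(methoxymethoxy)phenyl]propanoic acid F5. Coupling with 1H-benzotriazole (N-ethyl-N′-(3-dimethylaminopropyl)carbodiimide hydrochloride, CH2Cl2) would give 1-(1H-benzotriazol-1-yl)-3-[3,4-bis(methoxymethoxy)phenyl]propan-1-one F6. Soft enolisation of 8 (MgBr2·OEt2, i-Pr2NEt, CH2Cl2, rt) and C-acylation by F6 would give 14 directly, without a strongly basic enolate.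

**Step 9.** Once C8 carries a free hydroxyl next to the enolised β-diketone, loss of water with aromatisation would remove the C8 oxygen for good. The fallback sets out from 13 and returns at 17. 13 would be desilylated first (HF·pyridine, pyridine, THF) to the diol 7-{3-[3,4-bis(methoxymethoxy)phenyl]-1-hydroxypropyl}-8-hydroxy-3-methyl-2,5,8,9-tetrahydro-1-benzoxepin-6(7H)-one F7, in which C7–H is not flanked by two carbonyls. Both carbinols would then be oxidised in one operation with excess Dess–Martin periodinane, so that 14 and 15 are never formed.

**Step 11.** Protic acid may add the C6 hydroxyl or methanol across C3=C4 or ionise the allyl aryl ether before both acetals are gone, and the freed catechol may oxidise. The fallback sets out from 17 and returns at 18 without Brønsted acid. TMSOTf and 2,2′-bipyridyl in MeCN at 0 °C convert aryl methoxymethyl ethers into aryl silyl ethers, here the persilylated 3-[3,4-bis(trimethylsilyloxy)phenyl]-1-[3-methyl-6,8-bis(trimethylsilyloxy)-2,5-dihydro-1-benzoxepin-7-yl]propan-1-one F8. Addition of water would hydrolyse all four silyl ethers to 18.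

## Further compounds

F1 | step 4 | 2-allyl-5-(tert-butyldimethylsilyloxy)cyclohexane-1,3-dione | C=CCC1C(=O)CC(O[Si](C)(C)C(C)(C)C)CC1=O
F2 | step 4 | 2-allyl-5-(tert-butyldimethylsilyloxy)-3-[(2-methylprop-2-en-1-yl)oxy]cyclohex-2-en-1-one (racemic, one enantiomer drawn) | C=CCC1=C(OCC(C)=C)C[C@H](O[Si](C)(C)C(C)(C)C)CC1=O
F3 | step 3 | (E)-4-bromo-1-chloro-2-methylbut-2-ene | ClC/C(C)=C/CBr
F4 | step 3 | 2-[(2E)-4-chloro-3-methylbut-2-en-1-yl]-5-(tert-butyldimethylsilyloxy)cyclohexane-1,3-dione | O=C1CC(O[Si](C)(C)C(C)(C)C)CC(=O)C1C/C=C(\C)CCl
F5 | step 7 | 3-[3,4-bis(methoxymethoxy)phenyl]propanoic acid | OC(=O)CCc1ccc(OCOC)c(OCOC)c1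
F6 | step 7 | 1-(1H-benzotriazol-1-yl)-3-[3,4-bis(methoxymethoxy)phenyl]propan-1-one | O=C(CCc1ccc(OCOC)c(OCOC)c1)n1nnc2ccccc12
F7 | step 9 | 7-{3-[3,4-bis(methoxymethoxy)phenyl]-1-hydroxypropyl}-8-hydroxy-3-methyl-2,5,8,9-tetrahydro-1-benzoxepin-6(7H)-one (racemic; diastereomer mixture) | CC1=CCC2=C(OC1)C[C@H](O)C(C(O)CCc3ccc(OCOC)c(OCOC)c3)C2=O
F8 | step 11 | 3-[3,4-bis(trimethylsilyloxy)phenyl]-1-[3-methyl-6,8-bis(trimethylsilyloxy)-2,5-dihydro-1-benzoxepin-7-yl]propan-1-one | CC1=CCc2c(cc(O[Si](C)(C)C)c(C(=O)CCc3ccc(O[Si](C)(C)C)c(O[Si](C)(C)C)c3)c2O[Si](C)(C)C)OC1
A1 | alternative 1 | 3-[3,4-bis(methoxymethoxy)phenyl]-1-(2,4,6-trihydroxyphenyl)propan-1-one | COCOc1ccc(CCC(=O)c2c(O)cc(O)cc2O)cc1OCOC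
A2 | alternative 1 | 6-{4-[3,4-bis(methoxymethoxy)phenyl]-2-oxobutyl}-4-hydroxy-2H-pyran-2-one | O=C1C=C(O)C=C(CC(=O)CCc2ccc(OCOC)c(OCOC)c2)O1
A3 | alternative 2 | 6,8-bis(methoxymethoxy)-3-methyl-2,5-dihydro-1-benzoxepine-7-carbaldehyde | CC1=CCc2c(cc(OCOC)c(C=O)c2OCOC)OC1
A4 | alternative 2 | 4-fluoro-3-[(2Z)-4-hydroxy-3-methylbut-2-en-1-yl]-2,6-bis(methoxymethoxy)benzaldehyde | O=Cc1c(OCOC)c(C/C=C(/C)CO)c(F)cc1OCOC
A5 | alternative 3 | 6,8-bis(tert-butyldimethylsilyloxy)-3-methyl-2,5-dihydro-1-benzoxepine | CC1=CCc2c(cc(O[Si](C)(C)C(C)(C)C)cc2O[Si](C)(C)C(C)(C)C)OC1
A6 | alternative 3 | [2,4-bis(tert-butyldimethylsilyloxy)-6-{[(2Z)-2-methyl-3-(trimethylsilyl)prop-2-en-1-yl]oxy}phenyl]methanol | OCc1c(O[Si](C)(C)C(C)(C)C)cc(O[Si](C)(C)C(C)(C)C)cc1OC/C(C)=C\[Si](C)(C)C
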